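**Retrosynthetic overview**

1. Numbering follows isochromen-1-one (C1 carbonyl, O2, C3, C4, C4a, C5–C8, C8a; side chain C1'–C11'; ring A = benzene ring, ring B = lactone ring). Target 15 ⇐ 8-O-methyl ether 14, by chelation-directed cleavage of the C8 methyl ether as the last step.
2. 14 ⇐ ester 12: ring B is closed by forming C4–C4a through a nickel-catalysed reductive union of two electrophilic carbons (C4a–Br on ring A and the primary C4–Cl). Ring A is bought; ring B is the only ring formed.
3. Enabling feature: C4 is a primary sp3 carbon next to C3, which carries O2, so C4–C3–O2 is a halohydrin ester that comes directly from epichlorohydrin. C4a is ortho to the carboxyl carbon C1 and meta to the oxygens on C6 and C8, so it is closed to Friedel–Crafts chemistry but addressable as a C–Br bond; the C1(=O)–O2 ester holds C4 and C4a in a 1,6 relation.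
4. 12 ⇐ 9 + (S)-oct-1-en-3-ol (cross-metathesis, then diimide; C6' from the chiral pool); 9 ⇐ acid 4 + chlorohydrin 7.
5. 7 ⇐ (R)-epichlorohydrin + but-3-en-1-ylmagnesium bromide (sets C3); 4 ⇐ 1-bromo-3,5-dimethoxybenzene (formylation, oxidation).

Key step: step 7

Remark: 1-bromo-3,5-dimethoxybenzene, but-3-en-1-ylmagnesium bromide (THF solution), (R)-epichlorohydrin and (S)-oct-1-en-3-ol are taken as purchasable; the free C6' hydroxyl is carried unprotected because no step after its introduction requires protection.

**Route**

Step 1
Reactants: 1 1-bromo-3,5-dimethoxybenzene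
Product: 3 2-bromo-4,6-dimethoxybenzaldehyde, via aryl iminium chloride 2 (not isolated)
Conditions: POCl3, DMF, 0 °C then 90 °C; aq. NaOAc, rt
Reagents that add atoms: N,N-dimethylformamide (CN(C)C=O); water (O)
Why: Vilsmeier–Haack formylation should occur mainly at the ring carbon ortho to one methoxy group and para to the other (next to bromine), the isomer from attack between the two methoxy groups being the minor path and removable by crystallisation.

Step 2
Reactants: 3 2-bromo-4,6-dimethoxybenzaldehyde
Product: 4 2-bromo-4,6-dimethoxybenzoic acid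
Conditions: NaClO2, NaH2PO4, 2-methyl-2-butene, t-BuOH/H2O, rt
Reagents that add atoms: sodium chlorite ([Na+].[O-]Cl=O)
Why: Pinnick oxidation converts the hindered aldehyde to the acid without touching the aryl bromide, and 2-methyl-2-butene traps hypochlorous acid so the electron-rich ring is not chlorinated.

Step 3
Reactants: 5 but-3-en-1-ylmagnesium bromide; 6 (R)-epichlorohydrin
Product: 7 (2R)-1-chlorohept-6-en-2-ol
Conditions: CuI (10 mol%), THF, −40 to −20 °C; then 1 M HCl, 0 °C
Reagents that add atoms: none
Why: Copper-catalysed Grignard opening of the epoxide at its unsubstituted carbon (SN2) leaves the C–O bond at the stereocenter intact, so the (R) configuration of 6 becomes the (R) carbinol that is C3 of the target, and the primary chloride is not displaced at low temperature.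

Step 4
Reactants: 4 2-bromo-4,6-dimethoxybenzoic acid; 7 (2R)-1-chlorohept-6-en-2-ol
Product: 9 (2R)-1-chlorohept-6-en-2-yl 2-bromo-4,6-dimethoxybenzoate, via acid chloride 8 (not isolated)
Conditions: (COCl)2, DMF (cat.), CH2Cl2, 0 °C to rt, evaporate; then 7, pyridine, DMAP (0.2 equiv), CH2Cl2, 0 to 40 °C
Reagents that add atoms: none
Why: Acylation of the secondary alcohol by the aroyl chloride under DMAP nucleophilic catalysis forms the ester without breaking the C–O bond at the stereocenter, so the configuration is retained.

Step 5
Reactants: 9 (2R)-1-chlorohept-6-en-2-yl 2-bromo-4,6-dimethoxybenzoate; 10 (S)-oct-1-en-3-ol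
Product: 11 (2R,6E,8S)-1-chloro-8-hydroxytridec-6-en-2-yl 2-bromo-4,6-dimethoxybenzoate
Conditions: second-generation Grubbs catalyst RuCl2(=CHPh)(PCy3)(H2IMes) (5 mol%), 10 (3 equiv), CH2Cl2, 40 °C
Reagents that add atoms: none
Why: Olefin cross-metathesis between a fast-dimerising terminal alkene and an excess of a slowly dimerising secondary allylic alcohol should favour the cross product, with the carbinol stereocenter of 10 carried over unchanged and the alkene geometry irrelevant because the double bond is saturated next.

Step 6
Reactants: 11 (2R,6E,8S)-1-chloro-8-hydroxytridec-6-en-2-yl 2-bromo-4,6-dimethoxybenzoate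
Product: 12 (2R,8S)-1-chloro-8-hydroxytridecan-2-yl 2-bromo-4,6-dimethoxybenzoate
Conditions: 2-nitrobenzenesulfonyl hydrazide (excess, in portions), Et3N, CH2Cl2, rt
Reagents that add atoms: none
Why: Diimide reduction (concerted syn transfer of two hydrogens from HN=NH made in the flask) saturates the C=C bond without hydrogenolysis of the aryl bromide, the alkyl chloride or the allylic C–O bond, so neither stereocenter is affected.

Step 7
Reactants: 12 (2R,8S)-1-chloro-8-hydroxytridecan-2-yl 2-bromo-4,6-dimethoxybenzoate
Product: 14 (3R)-3-[(6S)-6-hydroxyundecyl]-6,8-dimethoxy-3,4-dihydroisochromen-1-one, via alkyl iodide 13 (not isolated)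
Conditions: NiBr2(dme) (10 mol%), 4,4'-di-tert-butyl-2,2'-bipyridine (12 mol%), NaI (50 mol%), Mn powder (3 equiv), DMA, 70 °C, 12 added over 8 h to a final 0.01 M
Reagents that add atoms: none
Why: Proposed new method: zerovalent nickel (from NiBr2(dme), the bipyridine ligand and Mn) should insert into the C4a–Br bond of 12 while iodide slowly converts the C4–Cl end into iodide 13, from which a monovalent nickel halide abstracts iodine to give the primary C4 radical; this radical is captured by the aryl nickel centre on the same molecule, and reductive elimination from the resulting trivalent, seven-membered aryl(alkyl)nickel ring forms C4–C4a before Mn returns nickel to the zerovalent state. The closest known reaction type is the intermolecular nickel-catalysed reductive cross-electrophile coupling of aryl bromides with primary alkyl halides (bipyridine ligand, Zn or Mn as reductant), which joins two electrophilic carbons without a preformed organometallic; the untested element is ring closure across a benzoate ester with a β-acyloxy alkyl halide. Ring B closes as a six-membered ring by bond formation at the sp2 carbon C4a, through C–C reductive elimination that contracts the seven-membered nickelacycle, with the C1(=O)–O2 ester as the tether. No stereocenter is formed: C3 (R) and C6' (S) are carried in from 6 and 10, and C3 is not the radical carbon, so it stays intact as long as radical capture outruns a 1,2-acyloxy shift. The step needs intramolecular hetero-coupling to win over oligomerisation, hydrodehalogenation and β-elimination of the carboxylate; the single C–Br bond at C4a fixes the site on ring A, the ester tether makes six-membered closure the only short-range pairing, fast insertion at C–Br against slow iodide-gated radical formation at C4 means each radical is born on a molecule that already carries aryl nickel, high dilution suppresses intermolecular coupling, and Mn in place of Zn avoids an alkylzinc and its Boord-type elimination.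

Step 8
Reactants: 14 (3R)-3-[(6S)-6-hydroxyundecyl]-6,8-dimethoxy-3,4-dihydroisochromen-1-one
Product: 15 (3R)-8-hydroxy-3-[(6S)-6-hydroxyundecyl]-6-methoxy-3,4-dihydroisochromen-1-one
Conditions: BCl3 (1 M in CH2Cl2, 3 equiv), CH2Cl2, −78 to 0 °C; then aq. NaHCO3
Reagents that add atoms: none
Why: Chelation of boron between the lactone carbonyl oxygen and the peri C8 methoxy oxygen directs chloride attack to that methyl group only (selective demethylation of an ortho-carbonyl aryl methyl ether), so the C6 methoxy group, the lactone and both stereocenters should remain untouched, the side-chain borate being hydrolysed on work-up.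

**Compound list**

1 | 1-bromo-3,5-dimethoxybenzene | COc1cc(Br)cc(OC)c1 | starting material
2 | aryl iminium chloride: N-[(2-bromo-4,6-dimethoxyphenyl)methylidene]-N-methylmethanaminium chloride (not isolated) | C[N+](C)=Cc1c(Br)cc(OC)cc1OC.[Cl-] | intermediate
3 | 2-bromo-4,6-dimethoxybenzaldehyde | O=Cc1c(Br)cc(OC)cc1OC | intermediate
4 | 2-bromo-4,6-dimethoxybenzoic acid | OC(=O)c1c(Br)cc(OC)cc1OC | intermediate
5 | but-3-en-1-ylmagnesium bromide | C=CCC[Mg]Br | starting material
6 | (R)-epichlorohydrin, (2R)-2-(chloromethyl)oxirane | ClC[C@H]1CO1 | starting material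
7 | (2R)-1-chlorohept-6-en-2-ol | C=CCCC[C@H](CCl)O | intermediate
8 | acid chloride: 2-bromo-4,6-dimethoxybenzoyl chloride (not isolated) | ClC(=O)c1c(Br)cc(OC)cc1OC | intermediate
9 | (2R)-1-chlorohept-6-en-2-yl 2-bromo-4,6-dimethoxybenzoate | C=CCCC[C@H](CCl)OC(=O)c1c(Br)cc(OC)cc1OC | intermediate
10 | (S)-oct-1-en-3-ol | CCCCC[C@H](O)C=C | starting material
11 | (2R,6E,8S)-1-chloro-8-hydroxytridec-6-en-2-yl 2-bromo-4,6-dimethoxybenzoate | CCCCC[C@H](O)/C=C/CCC[C@H](CCl)OC(=O)c1c(Br)cc(OC)cc1OC | intermediate
12 | (2R,8S)-1-chloro-8-hydroxytridecan-2-yl 2-bromo-4,6-dimethoxybenzoate | CCCCC[C@H](O)CCCCC[C@H](CCl)OC(=O)c1c(Br)cc(OC)cc1OC | intermediate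
13 | alkyl iodide: (2R,8S)-8-hydroxy-1-iodotridecan-2-yl 2-bromo-4,6-dimethoxybenzoate (not isolated) | CCCCC[C@H](O)CCCCC[C@H](CI)OC(=O)c1c(Br)cc(OC)cc1OC | intermediate
14 | (3R)-3-[(6S)-6-hydroxyundecyl]-6,8-dimethoxy-3,4-dihydroisochromen-1-one | CCCCC[C@H](O)CCCCC[C@@H]1Cc2cc(OC)cc(OC)c2C(=O)O1 | intermediate
15 | (3R)-8-hydroxy-3-[(6S)-6-hydroxyundecyl]-6-methoxy-3,4-dihydroisochromen-1-one | CCCCC[C@H](O)CCCCC[C@@H]1Cc2cc(OC)cc(O)c2C(=O)O1 | target

**Step count and risks**

Total step count: 8. Longest linear sequence: 7 steps (1 to 15 through steps 1, 2, 4, 5, 6, 7 and 8; step 3 is the side branch).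

Steps most likely to fail:

Step 7 (proposed new method). What may go wrong: capture of the C4 radical by the aryl nickel centre across the ester, which prefers the conformation that turns C4 away from C4a, may be slower than intermolecular coupling, hydrodehalogenation or a 1,2-acyloxy shift. The fallback uses polar, known chemistry: the same C4–C4a bond is made between two molecules and the lactone closes afterwards. It sets out from 4 and 7 and comes back at 14. Acid 4 is methylated (MeI, K2CO3, DMF) to methyl 2-bromo-4,6-dimethoxybenzoate F1, and chlorohydrin 7 is closed with powdered NaOH in Et2O to (2R)-2-(pent-4-en-1-yl)oxirane F2. Bromine–magnesium exchange on F1 (iPrMgCl·LiCl, THF, −30 °C) should give [3,5-dimethoxy-2-(methoxycarbonyl)phenyl]magnesium chloride F3, which with CuI (10 mol%) opens F2 at its CH2 end to give, after work-up, methyl 2-[(2R)-2-hydroxyhept-6-en-1-yl]-4,6-dimethoxybenzoate F4. F4 lactonises (TsOH, toluene, 60 °C) to (3R)-6,8-dimethoxy-3-(pent-4-en-1-yl)-3,4-dihydroisochromen-1-one F5. Cross-metathesis of F5 with 10 under the conditions of step 5 gives (3R)-3-[(4E,6S)-6-hydroxyundec-4-en-1-yl]-6,8-dimethoxy-3,4-dihydroisochromen-1-one F6, and diimide reduction as in step 6 returns 14.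

Step 5. What may go wrong: homodimerisation of 9 and ruthenium-hydride isomerisation of the free allylic alcohol to a saturated ketone may outrun the cross-metathesis. The fallback avoids metathesis and sets the C6' stereocenter by catalyst-controlled reduction; it sets out from 9 and comes back at 11. Lemieux–Johnson cleavage of the terminal alkene of 9 (OsO4 cat., NaIO4, 2,6-lutidine, dioxane/H2O) gives (2R)-1-chloro-6-oxohexan-2-yl 2-bromo-4,6-dimethoxybenzoate F7. Horner–Wadsworth–Emmons reaction of F7 with commercial dimethyl (2-oxoheptyl)phosphonate (LiCl, DBU, MeCN) gives (2R,6E)-1-chloro-8-oxotridec-6-en-2-yl 2-bromo-4,6-dimethoxybenzoate F8. Corey–Bakshi–Shibata reduction of F8 with the (R)-2-methyl oxazaborolidine and catecholborane (toluene, −78 °C), the alkenyl group acting as the large substituent, should deliver the (8S)-alcohol 11.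

Step 4. What may go wrong: acylation by the di-ortho-substituted aroyl chloride 8 may be slow, with competing base-induced closure of 7 to its epoxide. In the fallback the carboxylate acts as the nucleophile at carbon, with inversion, so the hindered carbonyl is never attacked; it sets out from 4 and 5 and comes back at 9. Grignard reagent 5 opens commercial (S)-epichlorohydrin under the conditions of step 3 to give (2S)-1-chlorohept-6-en-2-ol F9, and Mitsunobu esterification of 4 with F9 (PPh3, DIAD, toluene, 0 °C to rt) gives 9 with inversion at the carbinol carbon.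

**Further compounds**

F1 | step 7 | methyl 2-bromo-4,6-dimethoxybenzoate | COC(=O)c1c(Br)cc(OC)cc1OC
F2 | step 7 | (2R)-2-(pent-4-en-1-yl)oxirane | C=CCCC[C@@H]1CO1
F3 | step 7 | [3,5-dimethoxy-2-(methoxycarbonyl)phenyl]magnesium chloride | COC(=O)c1c([Mg]Cl)cc(OC)cc1OC
F4 | step 7 | methyl 2-[(2R)-2-hydroxyhept-6-en-1-yl]-4,6-dimethoxybenzoate | COC(=O)c1c(C[C@H](O)CCCC=C)cc(OC)cc1OC
F5 | step 7 | (3R)-6,8-dimethoxy-3-(pent-4-en-1-yl)-3,4-dihydroisochromen-1-one | C=CCCC[C@@H]1Cc2cc(OC)cc(OC)c2C(=O)O1
F6 | step 7 | (3R)-3-[(4E,6S)-6-hydroxyundec-4-en-1-yl]-6,8-dimethoxy-3,4-dihydroisochromen-1-one | CCCCC[C@H](O)/C=C/CCC[C@@H]1Cc2cc(OC)cc(OC)c2C(=O)O1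
F7 | step 5 | (2R)-1-chloro-6-oxohexan-2-yl 2-bromo-4,6-dimethoxybenzoate | O=CCCC[C@H](CCl)OC(=O)c1c(Br)cc(OC)cc1OC
F8 | step 5 | (2R,6E)-1-chloro-8-oxotridec-6-en-2-yl 2-bromo-4,6-dimethoxybenzoate | CCCCCC(=O)/C=C/CCC[C@H](CCl)OC(=O)c1c(Br)cc(OC)cc1OC
F9 | step 4 | (2S)-1-chlorohept-6-en-2-ol | C=CCCC[C@@H](CCl)O
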